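**Retrosynthetic overview**
- Last ring: the γ-lactone, closed by attack of the 8-OH on the C12 tert-butyl ester after 6-O-angeloylation.
- First ring: the ten-membered carbocycle, closed at C6–C7 (the C1–C10 closure of farnesyl diphosphate) by intramolecular indium allylation of an open-chain farnesane-type bromo-ester aldehyde; this step also sets C6 and C7.
- The (Z)-2-(bromomethyl)enoate comes from a Morita–Baylis–Hillman reaction at the C7 aldehyde, then allylic bromination with transposition.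
- The ring-cis C1=C10 bond with oxidised C14 comes from a Horner–Wadsworth–Emmons union of a D-glutamate-derived lactone (C8) with an aldehyde made from geraniol (C4 by Sharpless epoxidation), then lactone reduction.
- Ring order: carbocycle (C6–C7) first, lactone (O8–C12) second.

Assumption: atoms carry germacrane numbers (C8 lactone carbinol, C6 angelate carbinol, C4 tertiary carbinol, C14 acetoxymethyl carbon, C12 lactone carbonyl); the target is (4S,6R,7S,8R) with a ring-cis C1=C10 bond (E by the CIP rules).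

**Route**

Step 1
Reactants: 1 geraniol
Product: 2 (2S,3S)-2,3-epoxygeraniol
Conditions: Ti(OiPr)4 (5 mol%), L-(+)-diethyl tartrate (7 mol%), tBuOOH, 4 Å molecular sieves, CH2Cl2, −20 °C
Reagents that add atoms: tert-butyl hydroperoxide, CC(C)(C)OO
Why: Sharpless asymmetric epoxidation of the allylic alcohol; the L-(+)-tartrate ligand directs oxygen to the face that gives the (2S,3S)-epoxide, which fixes the later C4 carbinol centre.

Step 2
Reactants: 2 (2S,3S)-2,3-epoxygeraniol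
Product: 3 (3S)-3,7-dimethyloct-6-ene-1,3-diol
Conditions: NaAlH2(OCH2CH2OMe)2, THF, 0 °C to rt
Reagents that add atoms: none
Why: Hydroxyl-directed hydride opening of the 2,3-epoxy alcohol at C2 gives the 1,3-diol; the C–O bond at the tertiary centre is not broken, so its configuration is kept.

Step 3
Reactants: 3 (3S)-3,7-dimethyloct-6-ene-1,3-diol
Product: 4 (4S)-2,2,4-trimethyl-4-(4-methylpent-3-en-1-yl)-1,3-dioxane
Conditions: Me2C(OMe)2, PPTS (cat.), CH2Cl2, rt
Reagents that add atoms: 2,2-dimethoxypropane, COC(C)(C)OC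
Why: Acid-catalysed transketalisation protects the 1,3-diol as its acetonide, which masks C6–OH and the tertiary C4–OH together.

Step 4
Reactants: 4 (4S)-2,2,4-trimethyl-4-(4-methylpent-3-en-1-yl)-1,3-dioxane
Product: 6 3-[(4S)-2,2,4-trimethyl-1,3-dioxan-4-yl]propanal, via ozonide 5 (not isolated)
Conditions: O3, CH2Cl2, −78 °C; then PPh3, −78 °C to rt
Reagents that add atoms: ozone, [O-][O+]=O
Why: Ozonolysis with reductive work-up cleaves the only alkene and gives the C1 aldehyde.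

Step 5
Reactants: 6 3-[(4S)-2,2,4-trimethyl-1,3-dioxan-4-yl]propanal, 7 (5R)-5-[(triphenylmethoxy)methyl]oxolan-2-one
Product: 9 (3E,5R)-3-{3-[(4S)-2,2,4-trimethyl-1,3-dioxan-4-yl]propylidene}-5-[(triphenylmethoxy)methyl]oxolan-2-one, via lithiated phosphonolactone 8 (not isolated)
Conditions: 7, LiN(iPr)2 (1.1 equiv), THF, −78 °C; ClP(O)(OEt)2; LiN(iPr)2 (1.2 equiv), −78 °C to rt; then 6, rt to 40 °C
Reagents that add atoms: none
Why: O-phosphorylation of the lactone enolate and a base-induced 1,3-phosphorus shift give the α-phosphono lactone anion, and its Horner–Wadsworth–Emmons olefination with 6 gives mainly the E-alkylidene lactone (chain trans to the carbonyl; minor Z isomer removed), which places C9 cis to C2 as the ring-cis C1=C10 bond needs.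

Step 6
Reactants: 9 (3E,5R)-3-{3-[(4S)-2,2,4-trimethyl-1,3-dioxan-4-yl]propylidene}-5-[(triphenylmethoxy)methyl]oxolan-2-one
Product: 10 (2E,4R)-2-{3-[(4S)-2,2,4-trimethyl-1,3-dioxan-4-yl]propylidene}-5-(triphenylmethoxy)pentane-1,4-diol
Conditions: iBu2AlH (4 equiv), CH2Cl2, −78 to 0 °C
Reagents that add atoms: none
Why: 1,2-Reduction of the α-alkylidene lactone opens it to the allylic C14 alcohol and the free 8-OH without touching the alkene geometry or C8.

Step 7
Reactants: 10 (2E,4R)-2-{3-[(4S)-2,2,4-trimethyl-1,3-dioxan-4-yl]propylidene}-5-(triphenylmethoxy)pentane-1,4-diol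
Product: 11 (2E,4R)-4-hydroxy-2-{3-[(4S)-2,2,4-trimethyl-1,3-dioxan-4-yl]propylidene}-5-(triphenylmethoxy)pentyl acetate
Conditions: AcCl (1.05 equiv), 2,4,6-collidine, CH2Cl2, −78 °C
Reagents that add atoms: acetyl chloride, CC(=O)Cl
Why: Selective acylation of the primary allylic alcohol over the hindered secondary 8-OH installs the C14 acetate of the target.

Step 8
Reactants: 11 (2E,4R)-4-hydroxy-2-{3-[(4S)-2,2,4-trimethyl-1,3-dioxan-4-yl]propylidene}-5-(triphenylmethoxy)pentyl acetate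
Product: 12 (2E,4R)-4-[(tert-butyldimethylsilyl)oxy]-2-{3-[(4S)-2,2,4-trimethyl-1,3-dioxan-4-yl]propylidene}-5-(triphenylmethoxy)pentyl acetate
Conditions: TBSCl, imidazole, DMF, rt
Reagents that add atoms: tert-butyldimethylsilyl chloride, CC(C)(C)[Si](C)(C)Cl
Why: Silylation gives a bulky, non-chelating 8-O-silyl ether that later steers the allylation and keeps 8-OH out of the way until the last step.

Step 9
Reactants: 12 (2E,4R)-4-[(tert-butyldimethylsilyl)oxy]-2-{3-[(4S)-2,2,4-trimethyl-1,3-dioxan-4-yl]propylidene}-5-(triphenylmethoxy)pentyl acetate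
Product: 13 (2E,6S)-2-{(2R)-2-[(tert-butyldimethylsilyl)oxy]-3-hydroxypropyl}-6,8-dihydroxy-6-methyloct-2-en-1-yl acetate
Conditions: CSA (0.2 equiv), MeOH/CH2Cl2 (1:1), 0 °C to rt
Reagents that add atoms: none
Why: Mild acid methanolysis removes the trityl ether and the acetonide in one operation, while the secondary TBS ether and the acetate survive.

Step 10
Reactants: 13 (2E,6S)-2-{(2R)-2-[(tert-butyldimethylsilyl)oxy]-3-hydroxypropyl}-6,8-dihydroxy-6-methyloct-2-en-1-yl acetate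
Product: 14 (2E,6S)-2-{(2R)-2-[(tert-butyldimethylsilyl)oxy]-3-oxopropyl}-6-hydroxy-6-methyl-8-oxooct-2-en-1-yl acetate
Conditions: Dess–Martin periodinane (3 equiv), pyridine, CH2Cl2, 0 °C to rt
Reagents that add atoms: none
Why: Dess–Martin oxidation turns both primary alcohols into aldehydes (C7 and C6) under non-epimerising conditions and leaves the tertiary alcohol alone.

Step 11
Reactants: 14 (2E,6S)-2-{(2R)-2-[(tert-butyldimethylsilyl)oxy]-3-oxopropyl}-6-hydroxy-6-methyl-8-oxooct-2-en-1-yl acetate, 15 tert-butyl acrylate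
Product: 16 tert-butyl (3RS,4R,6E,10S)-6-(acetoxymethyl)-4-[(tert-butyldimethylsilyl)oxy]-3,10-dihydroxy-10-methyl-2-methylidene-12-oxododec-6-enoate
Conditions: 15 (10 equiv), DABCO (1 equiv), MeOH (2 equiv), rt, 2–4 d
Reagents that add atoms: none
Why: Morita–Baylis–Hillman reaction; the α-silyloxy aldehyde (C7) is far more electrophilic than the unactivated C6 aldehyde and reacts selectively, and the new C7 carbinol centre is irrelevant because it is removed in step 12.

Step 12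
Reactants: 16 tert-butyl (3RS,4R,6E,10S)-6-(acetoxymethyl)-4-[(tert-butyldimethylsilyl)oxy]-3,10-dihydroxy-10-methyl-2-methylidene-12-oxododec-6-enoate
Product: 17 tert-butyl (2Z,4R,6E,10S)-6-(acetoxymethyl)-2-(bromomethyl)-4-[(tert-butyldimethylsilyl)oxy]-10-hydroxy-10-methyl-12-oxododeca-2,6-dienoate
Conditions: NBS, Me2S, CH2Cl2, −20 to 0 °C
Reagents that add atoms: N-bromosuccinimide, O=C1CCC(=O)N1Br
Why: Corey–Kim bromination of the allylic alcohol with allylic transposition (SN2') gives the thermodynamically preferred (Z)-2-(bromomethyl)enoate with C8 cis to CH2Br; the tertiary alcohol and the aldehyde do not react.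

Step 13
Reactants: 17 tert-butyl (2Z,4R,6E,10S)-6-(acetoxymethyl)-2-(bromomethyl)-4-[(tert-butyldimethylsilyl)oxy]-10-hydroxy-10-methyl-12-oxododeca-2,6-dienoate
Product: 19 tert-butyl 2-[(1R,2R,4E,8S,10R)-4-(acetoxymethyl)-2-[(tert-butyldimethylsilyl)oxy]-8,10-dihydroxy-8-methylcyclodec-4-en-1-yl]prop-2-enoate, via allylindium species 18 (not isolated)
Conditions: indium powder (3 equiv), THF/H2O (4:1), 0.002 M (slow addition of 17), rt
Reagents that add atoms: none
Why: Intramolecular indium Barbier allylation closes the ten-membered ring at C6–C7 through a chair transition state in which the geometrically stable Z-allylindium gives the 6,7-syn adduct and the aldehyde attacks C7 anti to the bulky 8-OTBS group (H8 eclipsed with C13 to relieve allylic 1,3-strain), which sets C6 and C7 as the target needs, while the tert-butyl ester stops the new 6-OH from lactonising.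

Step 14
Reactants: 19 tert-butyl 2-[(1R,2R,4E,8S,10R)-4-(acetoxymethyl)-2-[(tert-butyldimethylsilyl)oxy]-8,10-dihydroxy-8-methylcyclodec-4-en-1-yl]prop-2-enoate, 20 angelic acid
Product: 21 tert-butyl 2-[(1R,2R,4E,8S,10R)-4-(acetoxymethyl)-2-[(tert-butyldimethylsilyl)oxy]-8-hydroxy-8-methyl-10-{[(2Z)-2-methylbut-2-enoyl]oxy}cyclodec-4-en-1-yl]prop-2-enoate
Conditions: 20, 2,4,6-trichlorobenzoyl chloride, Et3N, toluene, rt; then 19, 75 °C
Reagents that add atoms: none
Why: Yamaguchi-type esterification through the mixed anhydride acylates the secondary 6-OH (the tertiary 4-OH is inert) with retention at C6 and without Z-to-E isomerisation of the angelate.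

Step 15
Reactants: 21 tert-butyl 2-[(1R,2R,4E,8S,10R)-4-(acetoxymethyl)-2-[(tert-butyldimethylsilyl)oxy]-8-hydroxy-8-methyl-10-{[(2Z)-2-methylbut-2-enoyl]oxy}cyclodec-4-en-1-yl]prop-2-enoate
Product: 23 (4S,6R,7S,8R)-14-acetoxy-6-(angeloyloxy)-4-hydroxygermacra-1(10),11(13)-dien-12,8-olide (CNP0270682.1), via hydroxy acid 22 (not isolated)
Conditions: CF3CO2H/CH2Cl2 (1:4), 0 °C to rt
Reagents that add atoms: none
Why: Acidolysis removes the secondary TBS ether and the tert-butyl ester (loss of isobutene), and the freed 8-OH closes the γ-lactone onto C12 (acid-catalysed lactonisation); no stereocentre is touched, so the trans-fused 8,12-olide follows from step 13.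

**Compound list**

1 | geraniol, (2E)-3,7-dimethylocta-2,6-dien-1-ol | CC(C)=CCC/C(C)=C/CO | starting material
2 | (2S,3S)-2,3-epoxygeraniol, [(2S,3S)-3-methyl-3-(4-methylpent-3-en-1-yl)oxiran-2-yl]methanol | CC(C)=CCC[C@]1(C)O[C@H]1CO | intermediate
3 | (3S)-3,7-dimethyloct-6-ene-1,3-diol | CC(C)=CCC[C@](C)(O)CCO | intermediate
4 | (4S)-2,2,4-trimethyl-4-(4-methylpent-3-en-1-yl)-1,3-dioxane | CC(C)=CCC[C@]1(C)OC(C)(C)OCC1 | intermediate
5 | 3,3-dimethyl-5-{2-[(4S)-2,2,4-trimethyl-1,3-dioxan-4-yl]ethyl}-1,2,4-trioxolane (ozonide) | CC1(C)OOC(CC[C@]2(C)OC(C)(C)OCC2)O1 | intermediate (not isolated)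
6 | 3-[(4S)-2,2,4-trimethyl-1,3-dioxan-4-yl]propanal | O=CCC[C@]1(C)OC(C)(C)OCC1 | intermediate
7 | (5R)-5-[(triphenylmethoxy)methyl]oxolan-2-one | O=C1O[C@@H](COC(c2ccccc2)(c2ccccc2)c2ccccc2)CC1 | starting material
8 | lithium enolate of diethyl [(5R)-2-oxo-5-[(triphenylmethoxy)methyl]oxolan-3-yl]phosphonate | [Li+].CCOP(=O)(OCC)C1=C([O-])O[C@@H](COC(c2ccccc2)(c2ccccc2)c2ccccc2)C1 | intermediate (not isolated)
9 | (3E,5R)-3-{3-[(4S)-2,2,4-trimethyl-1,3-dioxan-4-yl]propylidene}-5-[(triphenylmethoxy)methyl]oxolan-2-one | O=C1O[C@@H](COC(c2ccccc2)(c2ccccc2)c2ccccc2)C/C1=C\CC[C@]1(C)OC(C)(C)OCC1 | intermediate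
10 | (2E,4R)-2-{3-[(4S)-2,2,4-trimethyl-1,3-dioxan-4-yl]propylidene}-5-(triphenylmethoxy)pentane-1,4-diol | OC/C(C[C@@H](O)COC(c1ccccc1)(c1ccccc1)c1ccccc1)=C/CC[C@]1(C)OC(C)(C)OCC1 | intermediate
11 | (2E,4R)-4-hydroxy-2-{3-[(4S)-2,2,4-trimethyl-1,3-dioxan-4-yl]propylidene}-5-(triphenylmethoxy)pentyl acetate | CC(=O)OC/C(C[C@@H](O)COC(c1ccccc1)(c1ccccc1)c1ccccc1)=C/CC[C@]1(C)OC(C)(C)OCC1 | intermediate
12 | (2E,4R)-4-[(tert-butyldimethylsilyl)oxy]-2-{3-[(4S)-2,2,4-trimethyl-1,3-dioxan-4-yl]propylidene}-5-(triphenylmethoxy)pentyl acetate | CC(=O)OC/C(C[C@@H](O[Si](C)(C)C(C)(C)C)COC(c1ccccc1)(c1ccccc1)c1ccccc1)=C/CC[C@]1(C)OC(C)(C)OCC1 | intermediate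
13 | (2E,6S)-2-{(2R)-2-[(tert-butyldimethylsilyl)oxy]-3-hydroxypropyl}-6,8-dihydroxy-6-methyloct-2-en-1-yl acetate | CC(=O)OC/C(C[C@@H](O[Si](C)(C)C(C)(C)C)CO)=C/CC[C@](C)(O)CCO | intermediate
14 | (2E,6S)-2-{(2R)-2-[(tert-butyldimethylsilyl)oxy]-3-oxopropyl}-6-hydroxy-6-methyl-8-oxooct-2-en-1-yl acetate | CC(=O)OC/C(C[C@@H](O[Si](C)(C)C(C)(C)C)C=O)=C/CC[C@](C)(O)CC=O | intermediate
15 | tert-butyl acrylate | C=CC(=O)OC(C)(C)C | starting material
16 | tert-butyl (3RS,4R,6E,10S)-6-(acetoxymethyl)-4-[(tert-butyldimethylsilyl)oxy]-3,10-dihydroxy-10-methyl-2-methylidene-12-oxododec-6-enoate | CC(=O)OC/C(C[C@@H](O[Si](C)(C)C(C)(C)C)C(O)C(=C)C(=O)OC(C)(C)C)=C/CC[C@](C)(O)CC=O | intermediate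
17 | tert-butyl (2Z,4R,6E,10S)-6-(acetoxymethyl)-2-(bromomethyl)-4-[(tert-butyldimethylsilyl)oxy]-10-hydroxy-10-methyl-12-oxododeca-2,6-dienoate | CC(=O)OC/C(C[C@@H](O[Si](C)(C)C(C)(C)C)/C=C(\CBr)C(=O)OC(C)(C)C)=C/CC[C@](C)(O)CC=O | intermediate
18 | allylindium species from 17 (drawn as the RInBr2 part of the sesquibromide) | CC(=O)OC/C(C[C@@H](O[Si](C)(C)C(C)(C)C)/C=C(\C[In](Br)Br)C(=O)OC(C)(C)C)=C/CC[C@](C)(O)CC=O | intermediate (not isolated)
19 | tert-butyl 2-[(1R,2R,4E,8S,10R)-4-(acetoxymethyl)-2-[(tert-butyldimethylsilyl)oxy]-8,10-dihydroxy-8-methylcyclodec-4-en-1-yl]prop-2-enoate (ring-cis alkene) | C=C(C(=O)OC(C)(C)C)[C@H]1[C@H](O[Si](C)(C)C(C)(C)C)C/C(COC(C)=O)=C\CC[C@](C)(O)C[C@H]1O | intermediate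
20 | angelic acid, (2Z)-2-methylbut-2-enoic acid | C/C=C(/C)C(=O)O | starting material
21 | tert-butyl 2-[(1R,2R,4E,8S,10R)-4-(acetoxymethyl)-2-[(tert-butyldimethylsilyl)oxy]-8-hydroxy-8-methyl-10-{[(2Z)-2-methylbut-2-enoyl]oxy}cyclodec-4-en-1-yl]prop-2-enoate | C=C(C(=O)OC(C)(C)C)[C@H]1[C@H](O[Si](C)(C)C(C)(C)C)C/C(COC(C)=O)=C\CC[C@](C)(O)C[C@H]1OC(=O)/C(C)=C\C | intermediate
22 | 2-[(1S,2R,4E,8S,10R)-4-(acetoxymethyl)-2,8-dihydroxy-8-methyl-10-{[(2Z)-2-methylbut-2-enoyl]oxy}cyclodec-4-en-1-yl]prop-2-enoic acid | C=C(C(=O)O)[C@H]1[C@H](O)C/C(COC(C)=O)=C\CC[C@](C)(O)C[C@H]1OC(=O)/C(C)=C\C | intermediate (not isolated)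
23 | (4S,6R,7S,8R)-14-acetoxy-6-(angeloyloxy)-4-hydroxygermacra-1(10),11(13)-dien-12,8-olide, CNP0270682.1 | C=C1C(=O)O[C@@H]2C/C(COC(C)=O)=C\CC[C@](C)(O)C[C@@H](OC(=O)/C(C)=C\C)[C@@H]12 | target

**Step count and risks**

Total: 15 steps. Longest linear sequence: 15 steps (1 to 23); 7, 15 and 20 are bought.

The three steps most likely to fail:

Step 13 (macrocyclisation). Protonolysis of the allylindium or oligomerisation may beat ring closure, and the facial control at C7 by the 8-OTBS group rests on a model.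

Step 11 (Morita–Baylis–Hillman reaction on the dialdehyde). The C6 β-hydroxy aldehyde may react or degrade under the amine, and C8 may epimerise. Fallback: it sets out from 12 and comes back at 16, unmasking the two ends one after the other. HCO2H/Et2O removes only the trityl group and gives the primary alcohol (2E,4R)-4-[(tert-butyldimethylsilyl)oxy]-5-hydroxy-2-{3-[(4S)-2,2,4-trimethyl-1,3-dioxan-4-yl]propylidene}pentyl acetate F1. Dess–Martin oxidation gives the aldehyde (2E,4R)-4-[(tert-butyldimethylsilyl)oxy]-5-oxo-2-{3-[(4S)-2,2,4-trimethyl-1,3-dioxan-4-yl]propylidene}pentyl acetate F2. The reaction with 15 and DABCO, now on the only aldehyde, gives tert-butyl (3RS,4R,6E)-6-(acetoxymethyl)-4-[(tert-butyldimethylsilyl)oxy]-3-hydroxy-2-methylidene-9-[(4S)-2,2,4-trimethyl-1,3-dioxan-4-yl]non-6-enoate F3. Aqueous AcOH removes the acetonide to give tert-butyl (3RS,4R,6E,10S)-6-(acetoxymethyl)-4-[(tert-butyldimethylsilyl)oxy]-3,10,12-trihydroxy-10-methyl-2-methylidenedodec-6-enoate F4, and PhI(OAc)2 with catalytic TEMPO oxidises only its primary alcohol to give 16.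

Step 15 (acid end game). The tertiary 4-OH may eliminate or be acylated in CF3CO2H, and the angelate may migrate to O8 before the lactone closes. Fallback: it sets out from 21 and comes back at 23 by a non-protic route. Me3SiOTf with 2,6-lutidine turns the tert-butyl ester into the silyl ester and silylates the 4-OH, giving trimethylsilyl 2-[(1R,2R,4E,8S,10R)-4-(acetoxymethyl)-2-[(tert-butyldimethylsilyl)oxy]-8-methyl-10-{[(2Z)-2-methylbut-2-enoyl]oxy}-8-[(trimethylsilyl)oxy]cyclodec-4-en-1-yl]prop-2-enoate F5. HF·pyridine in THF removes all three silyl groups and gives the hydroxy acid 22, now isolated, and EDC with catalytic DMAP in CH2Cl2 closes the lactone to 23 under neutral conditions.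

**Further compounds**

F1 | step 11 | (2E,4R)-4-[(tert-butyldimethylsilyl)oxy]-5-hydroxy-2-{3-[(4S)-2,2,4-trimethyl-1,3-dioxan-4-yl]propylidene}pentyl acetate | CC(=O)OC/C(C[C@@H](O[Si](C)(C)C(C)(C)C)CO)=C/CC[C@]1(C)OC(C)(C)OCC1
F2 | step 11 | (2E,4R)-4-[(tert-butyldimethylsilyl)oxy]-5-oxo-2-{3-[(4S)-2,2,4-trimethyl-1,3-dioxan-4-yl]propylidene}pentyl acetate | CC(=O)OC/C(C[C@@H](O[Si](C)(C)C(C)(C)C)C=O)=C/CC[C@]1(C)OC(C)(C)OCC1
F3 | step 11 | tert-butyl (3RS,4R,6E)-6-(acetoxymethyl)-4-[(tert-butyldimethylsilyl)oxy]-3-hydroxy-2-methylidene-9-[(4S)-2,2,4-trimethyl-1,3-dioxan-4-yl]non-6-enoate | CC(=O)OC/C(C[C@@H](O[Si](C)(C)C(C)(C)C)C(O)C(=C)C(=O)OC(C)(C)C)=C/CC[C@]1(C)OC(C)(C)OCC1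
F4 | step 11 | tert-butyl (3RS,4R,6E,10S)-6-(acetoxymethyl)-4-[(tert-butyldimethylsilyl)oxy]-3,10,12-trihydroxy-10-methyl-2-methylidenedodec-6-enoate | CC(=O)OC/C(C[C@@H](O[Si](C)(C)C(C)(C)C)C(O)C(=C)C(=O)OC(C)(C)C)=C/CC[C@](C)(O)CCO
F5 | step 15 | trimethylsilyl 2-[(1R,2R,4E,8S,10R)-4-(acetoxymethyl)-2-[(tert-butyldimethylsilyl)oxy]-8-methyl-10-{[(2Z)-2-methylbut-2-enoyl]oxy}-8-[(trimethylsilyl)oxy]cyclodec-4-en-1-yl]prop-2-enoate | C=C(C(=O)O[Si](C)(C)C)[C@H]1[C@H](O[Si](C)(C)C(C)(C)C)C/C(COC(C)=O)=C\CC[C@](C)(O[Si](C)(C)C)C[C@H]1OC(=O)/C(C)=C\C
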